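**Retrosynthetic overview**

1. Labels: ring A = benzo ring of the dihydrobenzofuran; ring B = 3,5-dioxygenated aryl on its C3; ring C = 4-oxygenated phenyl on Cb; ring D = phenol ring on Ca that also carries the stilbene; ring E = 4-oxygenated phenyl on C2. Ca and Cb are the two sp3 carbons of the seven-membered ring (C9 and C8 of the tetracyclic core).
2. Target 31 ⇐ cleavage of nine methyl ethers and one aryl mesylate from 29. In 29 the seven-membered ring (furan C3, two carbons of ring B, Cb, Ca, C4 and C3a of ring A) is cut at the Cb–ring B bond, giving triarylethene 26 (Ca=Cb), the fully assembled open skeleton.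
3. Enabling feature: ring B has a carbon ortho to C3 that is ortho and para to its two oxygens, placed so that its bond to Cb closes a seven-membered ring, and Cb carries the donor ring C. With the ring D oxygen (ortho to Ca) worn as a mesylate, a proton goes only to Ca and the cation only to Cb; C3 alone then fixes Ca, Cb and, by reversible C2–O ionisation, C2.
4. 26 ⇐ Barluenga carbene cross-coupling of bromodihydrobenzofuran 24 with tosylhydrazone 20; 20 ⇐ Heck union of vinylbenzofuran 11 with bromo ketone 17.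
5. Both heterocycles come from one ketone 7: anionic cyclisation gives the benzofuran (first ring, 9); enantioselective rhodium-carbene C–H insertion gives the dihydrobenzofuran (second ring, 24, sets C3); the seven-membered ring is closed last.

Key step: step 14

Remark: Rh2(S-PTAD)4 in step 12 is assumed to deliver the 3S centre; should the sense of induction prove opposite, the mirror-image catalyst Rh2(R-PTAD)4 is used and nothing else changes.

**Route**

Step 1
Reactants: 1 2-bromo-4,6-dimethoxybenzaldehyde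
Product: 2 2-bromo-6-hydroxy-4-methoxybenzaldehyde
Conditions: BCl3 (1.2 equiv), CH2Cl2, −78 → 0 °C; then H2O
Reagents that add atoms: none
Why: Chelation-controlled ether cleavage, in which BCl3 bound to the aldehyde oxygen should remove only the methyl group of the ortho methoxy group and leave the para one intact.

Step 2
Reactants: 2 2-bromo-6-hydroxy-4-methoxybenzaldehyde; 3 4-methoxybenzyl chloride
Product: 4 2-bromo-4-methoxy-6-[(4-methoxybenzyl)oxy]benzaldehyde
Conditions: K2CO3, DMF, 60 °C
Reagents that add atoms: 4-methoxybenzyl chloride, COc1ccc(CCl)cc1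
Why: Williamson ether synthesis on the phenoxide installs the benzylic CH2 that becomes C2 of both furan rings.

Step 3
Reactants: 4 2-bromo-4-methoxy-6-[(4-methoxybenzyl)oxy]benzaldehyde; 5 (3,5-dimethoxyphenyl)magnesium chloride
Product: 6 rac-[2-bromo-4-methoxy-6-[(4-methoxybenzyl)oxy]phenyl](3,5-dimethoxyphenyl)methanol
Conditions: THF, −40 → 0 °C; then H2O
Reagents that add atoms: (3,5-dimethoxyphenyl)magnesium chloride, COc1cc(OC)cc([Mg]Cl)c1
Why: 1,2-Addition of the aryl Grignard reagent to the aldehyde should outrun halogen–magnesium exchange at low temperature, and the racemic carbinol centre is removed in step 4.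

Step 4
Reactants: 6 rac-[2-bromo-4-methoxy-6-[(4-methoxybenzyl)oxy]phenyl](3,5-dimethoxyphenyl)methanol
Product: 7 [2-bromo-4-methoxy-6-[(4-methoxybenzyl)oxy]phenyl](3,5-dimethoxyphenyl)methanone
Conditions: Dess–Martin periodinane, CH2Cl2, 23 °C
Reagents that add atoms: none
Why: Dess–Martin oxidation of a diaryl carbinol is mild and should leave the aryl bromide and the benzylic ether untouched.

Step 5
Reactants: 7 [2-bromo-4-methoxy-6-[(4-methoxybenzyl)oxy]phenyl](3,5-dimethoxyphenyl)methanone
Product: 9 4-bromo-3-(3,5-dimethoxyphenyl)-6-methoxy-2-(4-methoxyphenyl)-1-benzofuran, via 3-hydroxy-2,3-dihydrobenzofuran 8 (not isolated)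
Conditions: phosphazene base P4-t-Bu (30 mol %), 4 Å molecular sieves, toluene, 23 → 90 °C
Reagents that add atoms: none
Why: Anionic 5-exo-trig aldol-type cyclisation, in which the base reversibly deprotonates the ArCH2–O position, the carbanion adds to the ketone and the tertiary alkoxide 8 loses water with aromatisation, as known for 2-benzyloxybenzophenones.

Step 6
Reactants: 9 4-bromo-3-(3,5-dimethoxyphenyl)-6-methoxy-2-(4-methoxyphenyl)-1-benzofuran; 10 tributyl(vinyl)stannane
Product: 11 3-(3,5-dimethoxyphenyl)-4-ethenyl-6-methoxy-2-(4-methoxyphenyl)-1-benzofuran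
Conditions: Pd(PPh3)4 (5 mol %), toluene, 100 °C
Reagents that add atoms: tributyl(vinyl)stannane, C=C[Sn](CCCC)(CCCC)CCCC
Why: Stille coupling should exchange the hindered C4 bromide for a vinyl group under neutral conditions.

Step 7
Reactants: 12 5-bromo-2-hydroxybenzonitrile; 13 (4-methoxybenzyl)magnesium chloride
Product: 15 1-(5-bromo-2-hydroxyphenyl)-2-(4-methoxyphenyl)ethan-1-one, via magnesium ketimine 14 (not isolated)
Conditions: 13 (3 equiv), THF, 0 → 65 °C; then 2 M HCl, 23 °C
Reagents that add atoms: (4-methoxybenzyl)magnesium chloride, COc1ccc(C[Mg]Cl)cc1; water, O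
Why: Grignard addition to the nitrile (the first equivalent deprotonates the phenol) stops at the N-magnesio ketimine, which resists a second addition and hydrolyses to the 2-hydroxydeoxybenzoin.

Step 8
Reactants: 15 1-(5-bromo-2-hydroxyphenyl)-2-(4-methoxyphenyl)ethan-1-one; 16 methanesulfonyl chloride
Product: 17 4-bromo-2-[(4-methoxyphenyl)acetyl]phenyl methanesulfonate
Conditions: Et3N, CH2Cl2, 0 °C
Reagents that add atoms: methanesulfonyl chloride, CS(=O)(=O)Cl
Why: Sulfonylation of the phenol masks the ring D oxygen as a non-nucleophilic, electron-withdrawing group that steps 9 to 14 should all tolerate.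

Step 9
Reactants: 11 3-(3,5-dimethoxyphenyl)-4-ethenyl-6-methoxy-2-(4-methoxyphenyl)-1-benzofuran; 17 4-bromo-2-[(4-methoxyphenyl)acetyl]phenyl methanesulfonate
Product: 18 4-[(E)-2-[3-(3,5-dimethoxyphenyl)-6-methoxy-2-(4-methoxyphenyl)-1-benzofuran-4-yl]ethenyl]-2-[(4-methoxyphenyl)acetyl]phenyl methanesulfonate
Conditions: Pd(OAc)2 (5 mol %), P(o-tol)3 (10 mol %), Et3N, DMF, 100 °C
Reagents that add atoms: none
Why: Heck reaction of the aryl bromide with the terminal styrene should give the E-stilbene by syn-insertion and syn-β-hydride elimination, the aryl mesylate being inert to palladium with this ligand.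

Step 10
Reactants: 18 the stilbene ketone of step 9; 19 4-methylbenzenesulfonohydrazide
Product: 20 4-[(E)-2-[3-(3,5-dimethoxyphenyl)-6-methoxy-2-(4-methoxyphenyl)-1-benzofuran-4-yl]ethenyl]-2-[2-(4-methoxyphenyl)-1-(tosylhydrazinylidene)ethyl]phenyl methanesulfonate (C=N isomer mixture)
Conditions: AcOH (cat.), MeOH–THF, 60 °C
Reagents that add atoms: 4-methylbenzenesulfonohydrazide, Cc1ccc(S(=O)(=O)NN)cc1
Why: Acid-catalysed condensation of the ketone with the sulfonyl hydrazide gives the tosylhydrazone, the carbene precursor for step 13.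

Step 11
Reactants: 7 [2-bromo-4-methoxy-6-[(4-methoxybenzyl)oxy]phenyl](3,5-dimethoxyphenyl)methanone; 21 hydrazine monohydrate
Product: 22 [2-bromo-4-methoxy-6-[(4-methoxybenzyl)oxy]phenyl](3,5-dimethoxyphenyl)methanone hydrazone (C=N isomer mixture)
Conditions: N2H4·H2O (excess), AcOH (cat.), n-BuOH, 110 °C
Reagents that add atoms: hydrazine, NN
Why: Condensation of the hindered diaryl ketone with a large excess of hydrazine under forcing conditions should give the free hydrazone and suppress azine formation.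

Step 12
Reactants: 22 the hydrazone of step 11
Product: 24 cis-(2R,3S)-4-bromo-3-(3,5-dimethoxyphenyl)-6-methoxy-2-(4-methoxyphenyl)-2,3-dihydro-1-benzofuran, via diazo compound 23 (not isolated)
Conditions: MnO2, CH2Cl2, 0 °C, filtration; then Rh2(S-PTAD)4 (dirhodium tetrakis[(S)-2-(adamantan-1-yl)-2-phthalimidoacetate], 1 mol %), CH2Cl2, −20 → 23 °C
Reagents that add atoms: none
Why: MnO2 dehydrogenates the hydrazone to diaryldiazomethane 23, whose dirhodium donor/donor carbene inserts into the benzylic ether C–H bond (1,5-insertion, five-membered ring), the chiral carboxylate ligands fixing C3 as S with C2 cis to it (2R), a C2 configuration that step 14 corrects.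

Step 13
Reactants: 24 cis-(2R,3S)-bromodihydrobenzofuran; 20 the tosylhydrazone of step 10
Product: 26 2-[1-[(2R,3S)-3-(3,5-dimethoxyphenyl)-6-methoxy-2-(4-methoxyphenyl)-2,3-dihydro-1-benzofuran-4-yl]-2-(4-methoxyphenyl)ethenyl]-4-[(E)-2-[3-(3,5-dimethoxyphenyl)-6-methoxy-2-(4-methoxyphenyl)-1-benzofuran-4-yl]ethenyl]phenyl methanesulfonate (triarylethene as E/Z mixture), via diazo compound 25 (not isolated)
Conditions: Pd2(dba)3 (2.5 mol %), XPhos (10 mol %), Cs2CO3, 1,4-dioxane, 100 °C
Reagents that add atoms: none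
Why: Barluenga cross-coupling, in which Bamford–Stevens fragmentation gives diazo compound 25, the arylpalladium bromide from 24 forms a palladium carbene, and aryl migration followed by β-hydride elimination gives the triarylethene, whose geometry is irrelevant because step 14 erases it.

Step 14
Reactants: 26 the triarylethene of step 13
Product: 29 4-[(E)-2-[3-(3,5-dimethoxyphenyl)-6-methoxy-2-(4-methoxyphenyl)-1-benzofuran-4-yl]ethenyl]-2-[(1S,8S,9R,16S)-4,6,12-trimethoxy-8,16-bis(4-methoxyphenyl)-15-oxatetracyclo[8.6.1.0^2,7.0^14,17]heptadeca-2(7),3,5,10(17),11,13-hexaen-9-yl]phenyl methanesulfonate, via trans-epimer 27 (not isolated), via benzylic cation 28 (not isolated)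
Conditions: CF3CO2H (20 equiv), CH2Cl2–(CF3)2CHOH, high dilution, 0 → 23 °C
Reagents that add atoms: none
Why: CF3CO2H protonates the Ca=Cb alkene at Ca only, since the cation on Cb is a 4-methoxybenzyl cation (ring C) whereas a cation on Ca would lie between the meta-dioxygenated ring A and the mesyloxy-deactivated ring D, and the stilbene of the benzofuran arm, which has no donor para to either alkene carbon, should stay unprotonated. The resulting cation 28 is attacked by the ring B carbon ortho to C3 (ortho and para to the two methoxy groups) in an intramolecular Friedel–Crafts alkylation, the closest known reaction type being the acid-promoted closure of ε-viniferin-type 4-styryl-dihydrobenzofurans to the ampelopsin B ring system. Mode of closure: the seven-membered ring forms by C–C bond formation between Cb and ring B, formally 7-exo-trig with respect to the quinoid resonance form of the cation, followed by loss of the arene proton. Stereocontrol comes from C3 alone: in the boat-like transition state ring D on Ca lies pseudo-equatorial on the outer face with Ca–H turned toward C3–H, and ring C on Cb lies pseudo-equatorial and trans to ring D, which gives 9R and 8S, while the Ca-epimeric cation, which would have to press ring D against C3, can revert to the alkene because protonation is reversible. In the same medium the 4-methoxybenzylic C2–O bond ionises reversibly and recloses to the more stable 2,3-trans ring (2R to 2S, compound 27), an event written here ahead of the cyclisation although either order leads to 29. The selectivities required are site selectivity of protonation and seven- over six-ring closure (ring B attacking a Ca cation), both secured by the donor ring C on Cb together with the mesylate on ring D, and intra- over intermolecular alkylation, secured by high dilution.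

Step 15
Reactants: 29 the cyclised mesylate of step 14
Product: 30 4-[(E)-2-[3-(3,5-dimethoxyphenyl)-6-methoxy-2-(4-methoxyphenyl)-1-benzofuran-4-yl]ethenyl]-2-[(1S,8S,9R,16S)-4,6,12-trimethoxy-8,16-bis(4-methoxyphenyl)-15-oxatetracyclo[8.6.1.0^2,7.0^14,17]heptadeca-2(7),3,5,10(17),11,13-hexaen-9-yl]phenol
Conditions: KOH, MeOH–THF–H2O, 60 °C
Reagents that add atoms: none
Why: Hydroxide attacks the sulfur of the aryl methanesulfonate and releases the ring D phenol, while methyl ethers, stilbene and both furan rings are stable to base.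

Step 16
Reactants: 30 the nonamethyl ether phenol of step 15
Product: 31 (1S,8S,9R,16S)-9-[5-[(E)-2-[3-(3,5-dihydroxyphenyl)-6-hydroxy-2-(4-hydroxyphenyl)-1-benzofuran-4-yl]ethenyl]-2-hydroxyphenyl]-8,16-bis(4-hydroxyphenyl)-15-oxatetracyclo[8.6.1.0^2,7.0^14,17]heptadeca-2(7),3,5,10(17),11,13-hexaene-4,6,12-triol (target)
Conditions: BBr3 (excess), CH2Cl2, −78 → 23 °C; then MeOH, H2O
Reagents that add atoms: none
Why: BBr3 cleaves all nine aryl methyl ethers through aryloxyboron intermediates, a reagent in regular use for permethylated oligostilbenes containing stilbene and dihydrobenzofuran units, and the 2,3-trans ring is the thermodynamic one so that C16 is not at risk.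

**Compound list**

1 | 2-bromo-4,6-dimethoxybenzaldehyde | O=Cc1c(Br)cc(OC)cc1OC | starting material
2 | 2-bromo-6-hydroxy-4-methoxybenzaldehyde | O=Cc1c(Br)cc(OC)cc1O | intermediate
3 | 4-methoxybenzyl chloride | COc1ccc(CCl)cc1 | starting material
4 | 2-bromo-4-methoxy-6-[(4-methoxybenzyl)oxy]benzaldehyde | O=Cc1c(Br)cc(OC)cc1OCc1ccc(OC)cc1 | intermediate
5 | (3,5-dimethoxyphenyl)magnesium chloride (THF solution) | COc1cc(OC)cc([Mg]Cl)c1 | starting material
6 | rac-[2-bromo-4-methoxy-6-[(4-methoxybenzyl)oxy]phenyl](3,5-dimethoxyphenyl)methanol | OC(c1cc(OC)cc(OC)c1)c1c(Br)cc(OC)cc1OCc1ccc(OC)cc1 | intermediate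
7 | [2-bromo-4-methoxy-6-[(4-methoxybenzyl)oxy]phenyl](3,5-dimethoxyphenyl)methanone | O=C(c1cc(OC)cc(OC)c1)c1c(Br)cc(OC)cc1OCc1ccc(OC)cc1 | intermediate
8 | 4-bromo-3-(3,5-dimethoxyphenyl)-6-methoxy-2-(4-methoxyphenyl)-2,3-dihydro-1-benzofuran-3-ol (as alkoxide, racemic diastereomer mixture, not isolated) | COc1ccc(C2Oc3cc(OC)cc(Br)c3C2(O)c2cc(OC)cc(OC)c2)cc1 | intermediate
9 | 4-bromo-3-(3,5-dimethoxyphenyl)-6-methoxy-2-(4-methoxyphenyl)-1-benzofuran | COc1ccc(-c2oc3cc(OC)cc(Br)c3c2-c2cc(OC)cc(OC)c2)cc1 | intermediate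
10 | tributyl(vinyl)stannane | C=C[Sn](CCCC)(CCCC)CCCC | starting material
11 | 3-(3,5-dimethoxyphenyl)-4-ethenyl-6-methoxy-2-(4-methoxyphenyl)-1-benzofuran | COc1ccc(-c2oc3cc(OC)cc(C=C)c3c2-c2cc(OC)cc(OC)c2)cc1 | intermediate
12 | 5-bromo-2-hydroxybenzonitrile | N#Cc1cc(Br)ccc1O | starting material
13 | (4-methoxybenzyl)magnesium chloride (THF solution) | COc1ccc(C[Mg]Cl)cc1 | starting material
14 | 4-bromo-2-[2-(4-methoxyphenyl)ethanimidoyl]phenol (ketimine, present as its magnesium salt, not isolated) | COc1ccc(CC(=N)c2cc(Br)ccc2O)cc1 | intermediate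
15 | 1-(5-bromo-2-hydroxyphenyl)-2-(4-methoxyphenyl)ethan-1-one | COc1ccc(CC(=O)c2cc(Br)ccc2O)cc1 | intermediate
16 | methanesulfonyl chloride | CS(=O)(=O)Cl | starting material
17 | 4-bromo-2-[(4-methoxyphenyl)acetyl]phenyl methanesulfonate | COc1ccc(CC(=O)c2cc(Br)ccc2OS(C)(=O)=O)cc1 | intermediate
18 | 4-[(E)-2-[3-(3,5-dimethoxyphenyl)-6-methoxy-2-(4-methoxyphenyl)-1-benzofuran-4-yl]ethenyl]-2-[(4-methoxyphenyl)acetyl]phenyl methanesulfonate | COc1ccc(-c2oc3cc(OC)cc(/C=C/c4ccc(OS(C)(=O)=O)c(C(=O)Cc5ccc(OC)cc5)c4)c3c2-c2cc(OC)cc(OC)c2)cc1 | intermediate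
19 | 4-methylbenzenesulfonohydrazide | Cc1ccc(S(=O)(=O)NN)cc1 | starting material
20 | tosylhydrazone of 18 (C=N isomer mixture) | COc1ccc(-c2oc3cc(OC)cc(/C=C/c4ccc(OS(C)(=O)=O)c(C(Cc5ccc(OC)cc5)=NNS(=O)(=O)c5ccc(C)cc5)c4)c3c2-c2cc(OC)cc(OC)c2)cc1 | intermediate
21 | hydrazine monohydrate | NN.O | starting material
22 | hydrazone of 7 (C=N isomer mixture) | NN=C(c1cc(OC)cc(OC)c1)c1c(Br)cc(OC)cc1OCc1ccc(OC)cc1 | intermediate
23 | 1-bromo-2-[diazo(3,5-dimethoxyphenyl)methyl]-5-methoxy-3-[(4-methoxybenzyl)oxy]benzene (not isolated) | [N-]=[N+]=C(c1cc(OC)cc(OC)c1)c1c(Br)cc(OC)cc1OCc1ccc(OC)cc1 | intermediate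
24 | cis-(2R,3S)-4-bromo-3-(3,5-dimethoxyphenyl)-6-methoxy-2-(4-methoxyphenyl)-2,3-dihydro-1-benzofuran | Brc1cc(OC)cc2c1[C@H](c1cc(OC)cc(OC)c1)[C@H](c1ccc(OC)cc1)O2 | intermediate
25 | diazo compound from 20: 2-[1-diazo-2-(4-methoxyphenyl)ethyl]-4-[(E)-2-(benzofuran-4-yl)ethenyl]phenyl methanesulfonate with the benzofuran of 11 (not isolated) | COc1ccc(-c2oc3cc(OC)cc(/C=C/c4ccc(OS(C)(=O)=O)c(C(Cc5ccc(OC)cc5)=[N+]=[N-])c4)c3c2-c2cc(OC)cc(OC)c2)cc1 | intermediate
26 | triarylethene with cis-(2R,3S)-dihydrobenzofuran (name as in step 13; E/Z mixture at Ca=Cb) | COc1ccc(-c2oc3cc(OC)cc(/C=C/c4ccc(OS(C)(=O)=O)c(C(=Cc5ccc(OC)cc5)c5cc(OC)cc6c5[C@H](c5cc(OC)cc(OC)c5)[C@H](c5ccc(OC)cc5)O6)c4)c3c2-c2cc(OC)cc(OC)c2)cc1 | intermediate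
27 | C2 epimer of 26 with trans-(2S,3S)-dihydrobenzofuran (not isolated) | COc1ccc(-c2oc3cc(OC)cc(/C=C/c4ccc(OS(C)(=O)=O)c(C(=Cc5ccc(OC)cc5)c5cc(OC)cc6c5[C@H](c5cc(OC)cc(OC)c5)[C@@H](c5ccc(OC)cc5)O6)c4)c3c2-c2cc(OC)cc(OC)c2)cc1 | intermediate
28 | 4-methoxybenzylic cation at Cb formed from 27 by protonation at Ca, Ca configured as in 29 (not isolated) | COc1ccc(-c2oc3cc(OC)cc(/C=C/c4ccc(OS(C)(=O)=O)c([C@H]([CH+]c5ccc(OC)cc5)c5cc(OC)cc6c5[C@H](c5cc(OC)cc(OC)c5)[C@@H](c5ccc(OC)cc5)O6)c4)c3c2-c2cc(OC)cc(OC)c2)cc1 | intermediate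
29 | cyclised mesylate, (1S,8S,9R,16S), name as in step 14 | COc1ccc(-c2oc3cc(OC)cc(/C=C/c4ccc(OS(C)(=O)=O)c([C@H]5c6cc(OC)cc7c6[C@H](c6cc(OC)cc(OC)c6[C@@H]5c5ccc(OC)cc5)[C@@H](c5ccc(OC)cc5)O7)c4)c3c2-c2cc(OC)cc(OC)c2)cc1 | intermediate
30 | nonamethyl ether phenol, (1S,8S,9R,16S), name as in step 15 | COc1ccc(-c2oc3cc(OC)cc(/C=C/c4ccc(O)c([C@H]5c6cc(OC)cc7c6[C@H](c6cc(OC)cc(OC)c6[C@@H]5c5ccc(OC)cc5)[C@@H](c5ccc(OC)cc5)O7)c4)c3c2-c2cc(OC)cc(OC)c2)cc1 | intermediate
31 | CNP0339094.1, (1S,8S,9R,16S), name as in step 16 | Oc1ccc(-c2oc3cc(O)cc(/C=C/c4ccc(O)c([C@H]5c6cc(O)cc7c6[C@H](c6cc(O)cc(O)c6[C@@H]5c5ccc(O)cc5)[C@@H](c5ccc(O)cc5)O7)c4)c3c2-c2cc(O)cc(O)c2)cc1 | target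

**Step count and risks**

Total step count: 16. Longest linear sequence: 12 steps (steps 1, 2, 3, 4, 5, 6, 9, 10, 13, 14, 15, 16).

Steps most likely to fail:

1. Step 14 (key step). What may go wrong: intermolecular Friedel–Crafts alkylation of the electron-rich benzofuran arm by cation 28 (oligomerisation), slow protonation of the arm's stilbene, incomplete facial discrimination at Ca, capture of the transient C2 cation by the alkene instead of by oxygen, or erosion at C3 by proton loss from that same cation. The fallback moves the ring closure ahead of the attachment of the benzofuran arm; it sets out from 24 and 17 and returns at 29. Bromide 24 is converted by copper-catalysed halogen exchange (CuI, NaI, N,N'-dimethylethane-1,2-diamine, dioxane, 110 °C) into (2R,3S)-3-(3,5-dimethoxyphenyl)-4-iodo-6-methoxy-2-(4-methoxyphenyl)-2,3-dihydro-1-benzofuran F1. Ketone 17 is condensed with 19 to its tosylhydrazone F2. F1 and F2 are coupled under the conditions of step 13 at 70 °C, where the aryl iodide should undergo oxidative addition ahead of the aryl bromide of F2, passing through the diazo compound F3 to the bromo triarylethene F4. Under the conditions of step 14, F4 should give, through its C2 epimer F5 and the benzylic cation F6, the cyclised bromide F7, a much smaller substrate that lacks the stilbene and the second benzofuran. Heck reaction of F7 with 11 under the conditions of step 9 then gives 29.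

2. Step 13. What may go wrong: slow oxidative addition and slow carbene migratory insertion at the hindered C4 position next to the C3 aryl group, so that diazo compound 25 is lost to 1,2-hydride shift or azine formation. The fallback replaces the carbene coupling by a Suzuki–Miyaura coupling; it sets out from 24 and 18 and returns at 26. Miyaura borylation of 24 (bis(pinacolato)diboron, PdCl2(dppf), KOAc, dioxane, 90 °C) gives the pinacol boronate F8. Ketone 18 is converted (KN(SiMe3)2, then N-phenylbis(trifluoromethanesulfonimide), THF, −78 °C) into the enol triflate F9. Coupling of F8 with F9 (Pd(OAc)2, SPhos, K3PO4, toluene–water, 80 °C) should give 26.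

3. Step 12. What may go wrong: sluggish formation of the diazo compound at the doubly ortho-substituted ketone, and loss of site- or enantioselectivity of the carbene (cyclopropanation of the benzyl ring, azine formation, low enantiomeric purity). The fallback is racemic reduction followed by resolution; it sets out from 9 and returns at 27. Ionic hydrogenation of 9 (Et3SiH, CF3CO2H, CH2Cl2) should give, after acid equilibration at C2, the racemic trans-dihydrobenzofuran F10. Preparative HPLC on a chiral stationary phase provides the (2S,3S) enantiomer F11. Coupling of F11 with 20 under the conditions of step 13 gives 27 directly, which step 14 converts into 29.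

**Further compounds**

F1 | step 14 | (2R,3S)-3-(3,5-dimethoxyphenyl)-4-iodo-6-methoxy-2-(4-methoxyphenyl)-2,3-dihydro-1-benzofuran | Ic1cc(OC)cc2c1[C@H](c1cc(OC)cc(OC)c1)[C@H](c1ccc(OC)cc1)O2
F2 | step 14 | 4-bromo-2-[2-(4-methoxyphenyl)-1-(tosylhydrazinylidene)ethyl]phenyl methanesulfonate | COc1ccc(CC(=NNS(=O)(=O)c2ccc(C)cc2)c2cc(Br)ccc2OS(C)(=O)=O)cc1
F3 | step 14 | 4-bromo-2-[1-diazo-2-(4-methoxyphenyl)ethyl]phenyl methanesulfonate (not isolated) | COc1ccc(CC(=[N+]=[N-])c2cc(Br)ccc2OS(C)(=O)=O)cc1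
F4 | step 14 | 4-bromo-2-[1-[(2R,3S)-3-(3,5-dimethoxyphenyl)-6-methoxy-2-(4-methoxyphenyl)-2,3-dihydro-1-benzofuran-4-yl]-2-(4-methoxyphenyl)ethenyl]phenyl methanesulfonate (E/Z mixture) | COc1ccc(C=C(c2cc(Br)ccc2OS(C)(=O)=O)c2cc(OC)cc3c2[C@H](c2cc(OC)cc(OC)c2)[C@H](c2ccc(OC)cc2)O3)cc1
F5 | step 14 | (2S,3S) epimer of F4 (not isolated) | COc1ccc(C=C(c2cc(Br)ccc2OS(C)(=O)=O)c2cc(OC)cc3c2[C@H](c2cc(OC)cc(OC)c2)[C@@H](c2ccc(OC)cc2)O3)cc1
F6 | step 14 | 4-methoxybenzylic cation at Cb from F5, Ca configured as in F7 (not isolated) | CS(=O)(=O)Oc1ccc(Br)cc1[C@H]([CH+]c1ccc(OC)cc1)c1cc(OC)cc2c1[C@H](c1cc(OC)cc(OC)c1)[C@@H](c1ccc(OC)cc1)O2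
F7 | step 14 | 4-bromo-2-[(1S,8S,9R,16S)-4,6,12-trimethoxy-8,16-bis(4-methoxyphenyl)-15-oxatetracyclo[8.6.1.0^2,7.0^14,17]heptadeca-2(7),3,5,10(17),11,13-hexaen-9-yl]phenyl methanesulfonate | CS(=O)(=O)Oc1ccc(Br)cc1[C@H]1c2cc(OC)cc3c2[C@H](c2cc(OC)cc(OC)c2[C@@H]1c1ccc(OC)cc1)[C@@H](c1ccc(OC)cc1)O3
F8 | step 13 | 2-[(2R,3S)-3-(3,5-dimethoxyphenyl)-6-methoxy-2-(4-methoxyphenyl)-2,3-dihydro-1-benzofuran-4-yl]-4,4,5,5-tetramethyl-1,3,2-dioxaborolane | CC1(C)OB(OC1(C)C)c1cc(OC)cc2c1[C@H](c1cc(OC)cc(OC)c1)[C@H](c1ccc(OC)cc1)O2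
F9 | step 13 | enol triflate of 18: 1-[5-[(E)-2-[3-(3,5-dimethoxyphenyl)-6-methoxy-2-(4-methoxyphenyl)-1-benzofuran-4-yl]ethenyl]-2-(mesyloxy)phenyl]-2-(4-methoxyphenyl)ethenyl trifluoromethanesulfonate | COc1ccc(-c2oc3cc(OC)cc(/C=C/c4ccc(OS(C)(=O)=O)c(C(OS(=O)(=O)C(F)(F)F)=Cc5ccc(OC)cc5)c4)c3c2-c2cc(OC)cc(OC)c2)cc1
F10 | step 12 | rac-trans-4-bromo-3-(3,5-dimethoxyphenyl)-6-methoxy-2-(4-methoxyphenyl)-2,3-dihydro-1-benzofuran (racemate, relative configuration 2S*,3S*) | Brc1cc(OC)cc2c1C(c1cc(OC)cc(OC)c1)C(c1ccc(OC)cc1)O2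
F11 | step 12 | trans-(2S,3S)-4-bromo-3-(3,5-dimethoxyphenyl)-6-methoxy-2-(4-methoxyphenyl)-2,3-dihydro-1-benzofuran | Brc1cc(OC)cc2c1[C@H](c1cc(OC)cc(OC)c1)[C@@H](c1ccc(OC)cc1)O2
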